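**Plan**
- Retrosynthesis: the two phenolic O–H become O–CH2Ph and the C9–C10 single bond of the tetracosyl chain becomes a C9=C10 alkene. That alkene is cut by cross-metathesis into a dec-9-enyl ester (C1–C9) and hexadec-1-ene (C10–C24). The two ArO–Bn bonds and then the ester O–C1 bond are cut last.
- Enabling feature: C9 and C10 lie inside the unbranched, unfunctionalised polymethylene chain, eight CH2 groups (C1–C8) from the ester oxygen and remote from the benzene ring. A C9=C10 alkene is therefore a traceless handle, erased by the same hydrogenation that removes both benzyl ethers.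
- Forward: the benzene ring is bought as 2,3-dihydroxybenzoic acid. The sequence is carboxylate O-alkylation, catechol benzylation, chain joining by cross-metathesis, then one global hydrogenation; no ring is formed.
- Stereochemistry: the target has no stereocentre, and the alkene geometry from the metathesis is removed in the last step.

Key step: step 3

Remark: 2,3-dihydroxybenzoic acid, 10-bromodec-1-ene and hexadec-1-ene are taken as commercial. Compound 6 is drawn as the E isomer although an E/Z mixture is expected; both isomers give the same product in step 4.

**Step 1**
Reactants: 1 2,3-dihydroxybenzoic acid; 2 10-bromodec-1-ene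
Product: 3 dec-9-en-1-yl 2,3-dihydroxybenzoate
Conditions: KHCO3 (1.2 equiv), DMF, 60 °C, N2
Reagents that add atoms: none
Why: Carboxylate O-alkylation (SN2): hydrogencarbonate deprotonates only the CO2H group and not the phenols, so the primary bromide should be attacked by the carboxylate alone.

**Step 2**
Reactants: 3 dec-9-en-1-yl 2,3-dihydroxybenzoate
Product: 4 dec-9-en-1-yl 2,3-bis(benzyloxy)benzoate
Conditions: BnBr (2.4 equiv), K2CO3 (3 equiv), DMF, 50 °C, N2
Reagents that add atoms: benzyl bromide, BrCc1ccccc1
Why: Williamson ether synthesis: K2CO3 in DMF generates both phenoxides (the hydrogen-bonded 2-OH included) and benzyl bromide is a reactive SN2 electrophile, while the alkyl ester and the remote alkene are inert under these anhydrous conditions.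

**Step 3**
Reactants: 4 dec-9-en-1-yl 2,3-bis(benzyloxy)benzoate; 5 hexadec-1-ene (3 equiv)
Product: 6 (E)-tetracos-9-en-1-yl 2,3-bis(benzyloxy)benzoate
Conditions: Grubbs II (3 mol%), 1,4-benzoquinone (10 mol%), CH2Cl2, 40 °C, argon sweep
Reagents that add atoms: none
Why: Olefin cross-metathesis by the Chauvin mechanism: the Ru alkylidene adds [2+2] to one terminal alkene, the ruthenacyclobutane cycloreverts with loss of ethylene, and the new alkylidene repeats the sequence with the second alkene to give the C9=C10 internal alkene. The closest known reaction type is the cross-metathesis of two unhindered terminal (type I) alkenes with a second-generation Ru carbene. No ring is closed and no stereocentre is created; the E/Z geometry of the new alkene is immaterial because step 4 saturates it. The step needs cross- over homo-coupling, which the excess of cheap 5 and the removal of ethylene should secure, the nonpolar homodimer of 5 being separable on silica. It also needs the double bond not to migrate, since migration would give C23 and C25 homologues; the benzoquinone additive and mild temperature should suppress the Ru–H species responsible. The eight-methylene spacer keeps the alkene of 4 away from the ester carbonyl, and the benzyl ethers keep the catechol from binding ruthenium.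

**Step 4**
Reactants: 6 (E)-tetracos-9-en-1-yl 2,3-bis(benzyloxy)benzoate
Product: 7 tetracosyl 2,3-dihydroxybenzoate (Gentiside K)
Conditions: H2 (1 atm), 10% Pd/C, EtOAc–THF (1:1), rt (after silica filtration of 6 to remove Ru residues)
Reagents that add atoms: none
Why: Heterogeneous catalytic hydrogenation should saturate the disubstituted alkene and hydrogenolyse both aryl benzyl ethers in one operation, while the alkyl benzoate ester and the arene are untouched at 1 atm and room temperature.

**Compound list**
1 | 2,3-dihydroxybenzoic acid | OC(=O)c1cccc(O)c1O | starting material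
2 | 10-bromodec-1-ene | C=CCCCCCCCCBr | starting material
3 | dec-9-en-1-yl 2,3-dihydroxybenzoate | C=CCCCCCCCCOC(=O)c1cccc(O)c1O | intermediate
4 | dec-9-en-1-yl 2,3-bis(benzyloxy)benzoate | C=CCCCCCCCCOC(=O)c1cccc(OCc2ccccc2)c1OCc1ccccc1 | intermediate
5 | hexadec-1-ene | CCCCCCCCCCCCCCC=C | starting material
6 | (E)-tetracos-9-en-1-yl 2,3-bis(benzyloxy)benzoate | CCCCCCCCCCCCCC/C=C/CCCCCCCCOC(=O)c1cccc(OCc2ccccc2)c1OCc1ccccc1 | intermediate
7 | tetracosyl 2,3-dihydroxybenzoate (Gentiside K) | CCCCCCCCCCCCCCCCCCCCCCCCOC(=O)c1cccc(O)c1O | target

**Total step count:** 4
**Longest linear sequence:** 4 steps (from 1)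

**Steps most likely to fail**

Step 3. Homodimerisation of either partner may outrun the cross reaction, or Ru–H-mediated double-bond migration may scramble the chain length. The fallback replaces metathesis by carbonyl olefination at the same C9=C10 position and sets out from 4. Oxidative cleavage of the terminal alkene (cat. OsO4, NaIO4, 2,6-lutidine, dioxane–H2O) should give the aldehyde 9-oxononyl 2,3-bis(benzyloxy)benzoate F1. Separately, 1-bromopentadecane and PPh3 (MeCN, reflux) should give pentadecyl(triphenyl)phosphonium bromide F2. Its ylide (NaHMDS, THF, −78 °C) should undergo Wittig reaction with F1 at −78 to 0 °C to give (Z)-tetracos-9-en-1-yl 2,3-bis(benzyloxy)benzoate F3. F3 is the geometric isomer of 6, and under the conditions of step 4 it should come back to the route at 7.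

Step 1. Alkylation of the carboxylate by an unactivated primary bromide may be slow, and partial O-alkylation of the 3-OH or air oxidation of the catecholate may compete. The fallback protects first and forms the ester by acylation, setting out from 1. Exhaustive benzylation (BnBr, K2CO3, DMF) should give benzyl 2,3-bis(benzyloxy)benzoate F4. Saponification (NaOH, MeOH–THF–H2O, reflux, then acid) should give 2,3-bis(benzyloxy)benzoic acid F5. Steglich esterification with commercial dec-9-en-1-ol (EDC·HCl, DMAP, CH2Cl2) should then return to the route at 4, bypassing 3 and step 2.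

Step 4. Hydrogenolysis may stall through catalyst poisoning by residual ruthenium or through poor solubility of the waxy long-chain substrate, leaving partly benzylated material. The fallback separates the two tasks and sets out from 6. Diimide reduction (TsNHNH2, NaOAc, DME–H2O, reflux) should give tetracosyl 2,3-bis(benzyloxy)benzoate F6. Lewis-acid debenzylation (BCl3, pentamethylbenzene, CH2Cl2, −78 °C), which should leave the alkyl ester intact, returns to the route at 7.

**Further compounds**
F1 | step 3 | 9-oxononyl 2,3-bis(benzyloxy)benzoate | O=CCCCCCCCCOC(=O)c1cccc(OCc2ccccc2)c1OCc1ccccc1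
F2 | step 3 | pentadecyl(triphenyl)phosphonium bromide | CCCCCCCCCCCCCCC[P+](c1ccccc1)(c1ccccc1)c1ccccc1.[Br-]
F3 | step 3 | (Z)-tetracos-9-en-1-yl 2,3-bis(benzyloxy)benzoate | CCCCCCCCCCCCCC/C=C\CCCCCCCCOC(=O)c1cccc(OCc2ccccc2)c1OCc1ccccc1
F4 | step 1 | benzyl 2,3-bis(benzyloxy)benzoate | O=C(OCc1ccccc1)c1cccc(OCc2ccccc2)c1OCc1ccccc1
F5 | step 1 | 2,3-bis(benzyloxy)benzoic acid | OC(=O)c1cccc(OCc2ccccc2)c1OCc1ccccc1
F6 | step 4 | tetracosyl 2,3-bis(benzyloxy)benzoate | CCCCCCCCCCCCCCCCCCCCCCCCOC(=O)c1cccc(OCc2ccccc2)c1OCc1ccccc1
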